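(All runs were computed for an exercise; noise was put on by code.)

At early times substrate and coupling partner react fast. In the blue run substrate loses on average 0.920 min⁻¹ of the charge over the first 1.00 min. In the green run it has reached 33% by 2.50 min, and after that knee it stays between 28% and 35%.

common to all: substrate 0.20 M
- green: coupling partner 1.2 equiv; run made earlier
- blue: coupling partner 3.8 equiv; run made earlier
- delta: coupling partner 1.00 equiv; time 20 min
- alpha: coupling partner 2.50 equiv; time 20 min

| run | time / min | single product / % | substrate / % |
|---|---|---|---|
| green | 2.50 | 53 | 33 |
| green | 5.00 | 50 | 28 |
| green | 8.00 | 43 | 32 |
| green | 10.0 | 36 | 33 |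
| green | 12.0 | 29 | 34 |
| green | 15.0 | 28 | 35 |
| blue | 1.00 | 71 | 8 |
| blue | 2.00 | 63 | 4 |
| blue | 3.00 | 57 | 5 |
| blue | 5.00 | 48 | 9 |
| blue | 8.00 | 33 | 9 |
| blue | 15.0 | 14 | 2 |

(readings scatter by 1.5 percentage points)



- which of these holds the largest part of the substrate at the end of delta (other mono adduct / single product / double product / substrate)
- which of these holds the largest part of the substrate at the end of alpha (other mono adduct / single product / double product / substrate)
- single product at the end of alpha, in percent of the substrate charged

Single product stands highest at the first reading of both runs and then falls, so I draw its falling branch as one exponential, with a start level found by extrapolating that branch back to the time of mixing; this level is a figure of the reckoning, not an amount in the flask.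

Green constant: ln(53% / 28%) / (15.0 min − 2.50 min) = 0.0510 min⁻¹

Blue constant: ln(71% / 14%) / (15.0 min − 1.00 min) = 0.116 min⁻¹

Start levels, green and blue: 60.2% and 79.7%

In equivalents alpha lies half of the way from green to blue, so green's constant needs a correction of 0.0325 min⁻¹.

Alpha: 0.0835 min⁻¹, the drain constant, a pseudo-first-order constant read from the two runs

Alpha start level: 70.0%

On this curve alpha's single product crosses 0.5 of the charge at 4.02 min, has a half-life of 8.30 min, and heads towards zero, standing at 13.2% at the end.

The forecast names substrate for delta and double product for alpha, and gives 15% single product from 0.085/min and a peak near 70%, holding of the decay of single product that “it depends only weakly on partner”. My figure lies lower.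

Delta ends with substrate holding the largest part, 39.2%. Alpha ends with double product holding the largest part, 74.0%, and with single product at 14.3%.

    substrate + coupling partner ⇌ single product + released group (K = 3.00, k = 0.0840 M⁻¹ s⁻¹)
    substrate + coupling partner → other mono adduct + released group (k = 0.0150 M⁻¹ s⁻¹)
    coupling partner + single product → double product + released group (k = 0.00170 M⁻¹ s⁻¹)
    coupling partner + other mono adduct → double product + released group (k = 0.0390 M⁻¹ s⁻¹)

Alpha's single product stands at 32.8% at 10.0 min. The drain constant carried over the remaining time gives 14.2%, and alpha ends at 14.3%. A neighbouring flask, charged like alpha but with 0.620 equiv of coupling partner, lies below green in equivalents, on the line carried past its end. The line gives it a constant of 0.0366 min⁻¹, a start level of 55.9% and an end value of 26.9%, while that flask ends at 21.8%.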